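**Retrosynthetic overview**
1. Locants follow labdane numbering: ring A = C-1 to C-5 and C-10, ring B = C-5 to C-10, C-18 = 4α-CH2OH, C-19 = 4β-CH3, side chain C-11 to C-16, α = the face opposite the C-10 methyl.
2. C-12–C-13 is cut last: B-alkyl Suzuki–Miyaura coupling of a 9β-vinyl decalin triol (fragment 1) with an (R)-butenolide (E)-iodoalkene (fragment 2, butenolide ring by ring-closing metathesis).
3. The C-4 quaternary centre, 18-OH and 6α-OH come from LiAlH4 opening of an 18,6α-γ-lactone that can only be methylated on its β face; the lactone comes from a C-4 ketone (reductive cyanation) and a 6α-hydroxyl placed by conjugate borylation of a Δ5-4-enone.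
4. Ring B is closed by a one-flask [3+3] annulation of ring A with 4,4-dimethoxybutan-2-one: C-5 (silyl enol ether carbon) bonds to the acetal carbon C-6 and C-9 (γ-carbon of an (E)-allylboronate on C-10) bonds to the ketone carbon C-8. The enabling feature is that C-6/C-7/C-8 of ring B is a masked 3-oxobutanal (1,3-dioxygenated, C-8 a methyl carbinol) whose neighbours C-5 and C-9 both sit on quaternary C-10 and can each be made nucleophilic from outside ring B: C-5 through a C-4 carbonyl in ring A, C-9 through the C-11=C-12 allyl unit that survives as the vinyl handle.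
5. Ring order: ring A (commercial enone, C-10 by catalytic asymmetric conjugate addition), ring B (key step), temporary lactone ring (formed, then opened), butenolide ring (made separately, joined last).

Key step: step 3

Remark: in steps 1 and 11 the enantiomer of the chiral ligand or catalyst is taken to be the one that delivers the (R)-configured product drawn.

**Fragment 1 (decalin)**

Step 1
Reactants: 1 3-methylcyclohex-2-en-1-one
Product: 3 (R)-tert-butyldimethyl[(3-methyl-3-vinylcyclohex-1-en-1-yl)oxy]silane, via aluminium enolate 2 (not isolated)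
Conditions: CH2=CHMgBr, Me2AlCl, Et2O, −78 → 0 °C (gives Me2AlCH=CH2); then 1, Cu(O2CC4H3S) (copper thiophene-2-carboxylate, monovalent copper, 5 mol %), chiral N,N-bis(1-arylethyl)diarylphosphinamine ligand (5.5 mol %), Et2O, −30 °C; then TBSOTf, THF, −30 → 0 °C
Reagents that add atoms: vinylmagnesium bromide, C=C[Mg]Br; tert-butyldimethylsilyl triflate, CC(C)(C)[Si](C)(C)OS(=O)(=O)C(F)(F)F
Why: Copper-catalysed asymmetric conjugate addition of an alkenylalane to a β-substituted cyclohexenone sets the C-10 quaternary centre under ligand control, and silyl triflate trapping of the regiodefined aluminium enolate fixes the enol double bond at C-4/C-5, the only place from which C-5 can later act as the nucleophile.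

Step 2
Reactants: 3 (R)-silyl enol ether; 4 2-allyl-4,4,5,5-tetramethyl-1,3,2-dioxaborolane (allylboronic acid pinacol ester)
Product: 5 tert-butyldimethyl({(R)-3-methyl-3-[(E)-3-(4,4,5,5-tetramethyl-1,3,2-dioxaborolan-2-yl)prop-1-en-1-yl]cyclohex-1-en-1-yl}oxy)silane
Conditions: 4 (3 equiv), second-generation Grubbs catalyst (5 mol %), CH2Cl2, 40 °C
Reagents that add atoms: none
Why: Olefin cross-metathesis of the hindered vinyl group on a quaternary carbon, which does not homodimerise, with an excess of the unhindered allylboronate should give the (E)-γ-substituted allylboronate, the trisubstituted silyl enol ether being inert.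

Step 3
Reactants: 5 (E)-allylboronate silyl enol ether; 6 4,4-dimethoxybutan-2-one
Product: 9 8α-hydroxy-6-methoxy-8β,10β-dimethyl-9β-vinyldecalin-4-one (9α-H; epimer mixture at C-5 and C-6), via Mukaiyama adduct 7 (not isolated), via cyclic borate 8 (not isolated)
Conditions: 6 (1.1 equiv), TMSOTf (10 mol %), CH2Cl2, −78 °C; then solid NaHCO3, warm to 40 °C; aq. NaHCO3 work-up
Reagents that add atoms: none
Why: TMSOTf ionises the acetal of 6 to an oxocarbenium ion that is captured by C-5 of the silyl enol ether (Mukaiyama aldol-type addition to an acetal), and the methyl ketone C-8 now held on the ring is allylated intramolecularly by the pinacol allylboronate, whose γ-carbon C-9 attacks the carbonyl carbon and closes ring B in a 6-exo-trig mode. Both events are standard reaction types, the closest precedents being Lewis acid [3+3] cyclisations of 1,3-bis-nucleophiles with this same β-keto acetal and intramolecular allylborations that give trans-2-vinylcycloalkanols. The allyl transfer runs through a bicyclic chair Zimmerman–Traxler transition state in which the (E)-alkene places C-10 equatorial, so the carbonyl oxygen lies anti to C-10 across the new bond and becomes the equatorial 8α-hydroxyl, the smaller methyl takes the axial 8β position, and the vinyl group ends equatorial on C-9 with 9α-H; the fixed (R)-C-10 centre, whose methyl is axial on the forming ring, decides the absolute sense. C-5 and C-6 are formed without control, which does not matter because step 4 erases both. The step needs chemoselectivity between two nucleophiles and two electrophiles, which their reactivities secure (the enol ether is far more nucleophilic than the allylboronate and the oxocarbenium ion far more electrophilic than the ketone, so the first bond can only be C-5–C-6), and it needs the allylboronate to survive the Lewis acid, which the catalytic loading, the low temperature and the bicarbonate quench before warming secure.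

Step 4
Reactants: 9 β-methoxy ketone (epimer mixture)
Product: 10 (4aR,5R,6R)-6-hydroxy-4a,6-dimethyl-5-vinyl-3,4,4a,5,6,7-hexahydronaphthalen-1(2H)-one (labdane locants: Δ5-4-one; 8α-OH; 8β,10β-dimethyl; 9β-vinyl)
Conditions: DBU (2 equiv), toluene, 60 °C
Reagents that add atoms: none
Why: E1cB loss of methanol from the β-methoxy ketone (enolisation at C-5 towards the C-4 carbonyl) should converge all C-5/C-6 isomers on the single Δ5-4-enone, ring B fixing the alkene geometry.

Step 5
Reactants: 10 Δ5-4-enone
Product: 12 6α,8α-dihydroxy-8β,10β-dimethyl-9β-vinyl-5α-decalin-4-one (trans-decalin), via β-boryl ketone 11 (not isolated)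
Conditions: B2pin2 (1.2 equiv), CuCl (5 mol %), NaOtBu (10 mol %), bis[2-(diphenylphosphino)phenyl] ether (5 mol %), MeOH (2 equiv), THF, 23 °C; then NaBO3·4H2O, THF/H2O, 23 °C
Reagents that add atoms: bis(pinacolato)diboron (the boron of 11), CC1(C)OB(OC1(C)C)B1OC(C)(C)C(C)(C)O1; sodium perborate (the C-6 oxygen), [Na+].OO[B-](O)(O)O
Why: Copper-catalysed conjugate borylation should deliver boron to C-6 from the α face, away from the two axial β-methyl groups on C-8 and C-10, stereoretentive oxidation then gives the equatorial 6α-alcohol, and the C-5 hydrogen, α to the ketone, settles trans to the C-10 methyl under the mildly basic oxidation.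

Step 6
Reactants: 12 β-hydroxy ketone
Product: 13 8α-hydroxy-8β,10β-dimethyl-6α-(triethylsilyloxy)-9β-vinyl-5α-decalin-4-one
Conditions: TESOTf (1.1 equiv), 2,6-lutidine, CH2Cl2, −78 °C
Reagents that add atoms: triethylsilyl triflate, CC[Si](CC)(CC)OS(=O)(=O)C(F)(F)F
Why: Selective silylation of the secondary 6α-hydroxyl, the tertiary 8α-hydroxyl being much slower, blocks retro-aldol cleavage of the β-hydroxy ketone in the basic step that follows.

Step 7
Reactants: 13 silyl ether ketone
Product: 14 8α-hydroxy-8β,10β-dimethyl-6α-(triethylsilyloxy)-9β-vinyl-5α-decalin-4-carbonitrile (epimer mixture at C-4)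
Conditions: TosMIC (1.5 equiv), KOtBu (2.5 equiv), DME/t-BuOH, 0 → 40 °C
Reagents that add atoms: p-toluenesulfonylmethyl isocyanide, Cc1ccc(cc1)S(=O)(=O)C[N+]#[C-]
Why: van Leusen reductive cyanation converts the C-4 ketone into the one-carbon-homologated nitrile (the future C-18), the configuration at C-4 being unimportant because step 8 equilibrates it.

Step 8
Reactants: 14 nitrile (C-4 epimers)
Product: 17 8α-hydroxy-8β,10β-dimethyl-9β-vinyl-5α-decalin-18,6α-olide (trans-fused γ-lactone; 4β-H), via hydroxy nitrile 15 (not isolated), via iminolactone 16 (not isolated)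
Conditions: TBAF, THF, 23 °C; KOtBu (0.3 equiv), t-BuOH/THF, 60 °C; then 1 M aq. citric acid, 23 °C
Reagents that add atoms: water, O
Why: After desilylation the nitrile epimerises at C-4 under catalytic alkoxide, only the 4α (equatorial) nitrile can be reached by the peri 6α-alkoxide (5-exo-dig addition, Pinner-type), and mild acid hydrolysis of the cyclic imidate gives the γ-lactone, so the C-4 mixture is funnelled into one configuration.

Step 9
Reactants: 17 lactone
Product: 18 8α-hydroxy-4β,8β,10β-trimethyl-9β-vinyl-5α-decalin-18,6α-olide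
Conditions: LiN(i-Pr)2 (LDA, 2.5 equiv), THF, −78 → −40 °C; MeI, −78 → 0 °C
Reagents that add atoms: iodomethane, CI
Why: Alkylation of the lactone enolate, whose only α-carbon is C-4, must occur on the β face because the lactone bridge ties C-18 to the 6α-oxygen of the rigid trans-decalin (a cis-fused lactone cannot exist here), which sets the quaternary centre with 4β-methyl and 4α-carbonyl.

Step 10
Reactants: 18 methylated lactone
Product: 19 4α-(hydroxymethyl)-4β,8β,10β-trimethyl-9β-vinyl-5α-decalin-6α,8α-diol (vinyl triol)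
Conditions: LiAlH4, THF, 0 → 40 °C
Reagents that add atoms: none
Why: Hydride reduction of the γ-lactone releases the 18-hydroxymethyl group and the 6α-hydroxyl at once without touching any stereocentre or the vinyl group.

**Fragment 2 (butenolide iodoalkene)**

Step 11
Reactants: 20 methacrolein; 21 allenylboronic acid pinacol ester
Product: 23 (R)-2-methylhex-1-en-5-yn-3-ol, via borate ester 22 (not isolated)
Conditions: (R)-3,3'-bis(2,4,6-triisopropylphenyl)-1,1'-binaphthyl-2,2'-diyl hydrogen phosphate (5 mol %), 4 Å molecular sieves, toluene, −20 °C; aqueous work-up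
Reagents that add atoms: none
Why: Chiral phosphoric acid-catalysed propargylation of the aldehyde by the allenylboronate (SE2' through a six-membered transition state organised by the catalyst) sets the carbinol centre that becomes the butenolide γ-carbon.

Step 12
Reactants: 23 terminal alkyne
Product: 24 (R)-2-methylhept-1-en-5-yn-3-ol
Conditions: n-BuLi (2.1 equiv), THF, −78 → −20 °C; MeI (1.05 equiv), −78 → 0 °C
Reagents that add atoms: iodomethane, CI
Why: In the alkoxide–acetylide dianion the acetylide carbon is the more nucleophilic site, so C-methylation should give the 2-alkyne needed for a regiodefined hydrometalation.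

Step 13
Reactants: 24 internal alkyne
Product: 26 (R,E)-6-iodo-2-methylhepta-1,5-dien-3-ol, via alkenylzirconium 25 (not isolated)
Conditions: Cp2Zr(H)Cl (2.5 equiv), THF, 23 → 45 °C; then I2, 0 °C
Reagents that add atoms: iodine, II
Why: syn-Hydrozirconation of the homopropargylic 2-alkyne, equilibrated by excess reagent, places zirconium on the less hindered methyl-bearing carbon, and iodinolysis with retention gives the (E)-2-iodoalkene with the methyl cis to the carbinol chain.

Step 14
Reactants: 26 iodo dienol
Product: 27 (R,E)-6-iodo-2-methylhepta-1,5-dien-3-yl acrylate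
Conditions: acryloyl chloride, i-Pr2NEt, DMAP (cat.), CH2Cl2, −20 → 0 °C
Reagents that add atoms: acryloyl chloride, C=CC(=O)Cl
Why: Acylation of the secondary allylic alcohol installs the two remaining butenolide carbons without touching the stereocentre.

Step 15
Reactants: 27 acrylate
Product: 28 (R)-5-[(E)-3-iodobut-2-en-1-yl]-4-methylfuran-2(5H)-one
Conditions: second-generation Grubbs catalyst (10 mol %), toluene, 80 °C
Reagents that add atoms: none
Why: Ring-closing metathesis between the acrylate and the 1,1-disubstituted isopropenyl alkene forms the 4-methylbutenolide ring, the trisubstituted iodoalkene being too hindered and electron-poor to take part.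

**Union**

Step 16
Reactants: 19 vinyl triol; 28 butenolide iodoalkene
Product: 30 (R)-5-{(E)-5-[6α,8α-dihydroxy-4α-(hydroxymethyl)-4β,8β,10β-trimethyl-5α-decalin-9β-yl]-3-methylpent-2-en-1-yl}-4-methylfuran-2(5H)-one (CNP0147582.1), via B-alkyl-9-BBN 29 (not isolated)
Conditions: 9-BBN dimer (excess), THF, 23 °C; then 28, Pd(dppf)Cl2 (10 mol %), AsPh3, K3PO4 (3 M aq.), DMF, 23 °C
Reagents that add atoms: none
Why: anti-Markovnikov hydroboration of the only alkene of 19 and B-alkyl Suzuki–Miyaura coupling with the (E)-iodoalkene, with retention of geometry, joins C-12 to C-13 and completes the skeleton with all hydroxyls free.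

**Compound list**
1 | 3-methylcyclohex-2-en-1-one | CC1=CC(=O)CCC1 | starting material
2 | dimethylaluminium enolate of 3-methyl-3-vinylcyclohexanone (enolate double bond towards the quaternary carbon) | C=C[C@@]1(C)CCCC(O[Al](C)C)=C1 | intermediate
3 | (R)-tert-butyldimethyl[(3-methyl-3-vinylcyclohex-1-en-1-yl)oxy]silane | C=C[C@@]1(C)CCCC(O[Si](C)(C)C(C)(C)C)=C1 | intermediate
4 | 2-allyl-4,4,5,5-tetramethyl-1,3,2-dioxaborolane | C=CCB1OC(C)(C)C(C)(C)O1 | starting material
5 | tert-butyldimethyl({(R)-3-methyl-3-[(E)-3-(pinacolatoboryl)prop-1-en-1-yl]cyclohex-1-en-1-yl}oxy)silane | CC1(C)OB(C/C=C/[C@@]2(C)CCCC(O[Si](C)(C)C(C)(C)C)=C2)OC1(C)C | intermediate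
6 | 4,4-dimethoxybutan-2-one | CC(=O)CC(OC)OC | starting material
7 | (3R)-2-(1-methoxy-3-oxobutyl)-3-methyl-3-[(E)-3-(pinacolatoboryl)prop-1-en-1-yl]cyclohexan-1-one (mixture at C-2 and at the methoxy carbon) | CC(=O)CC(OC)C1C(=O)CCC[C@]1(C)/C=C/CB1OC(C)(C)C(C)(C)O1 | intermediate
8 | pinacol borate ester of 9 (boron on the 8α-oxygen) | C=C[C@@H]1[C@@]2(C)CCCC(=O)C2C(OC)C[C@@]1(C)OB1OC(C)(C)C(C)(C)O1 | intermediate
9 | 8α-hydroxy-6-methoxy-8β,10β-dimethyl-9β-vinyldecalin-4-one (mixture at C-5 and C-6) | C=C[C@@H]1[C@@]2(C)CCCC(=O)C2C(OC)C[C@@]1(C)O | intermediate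
10 | (4aR,5R,6R)-6-hydroxy-4a,6-dimethyl-5-vinyl-3,4,4a,5,6,7-hexahydronaphthalen-1(2H)-one | C=C[C@@H]1[C@@]2(C)CCCC(=O)C2=CC[C@@]1(C)O | intermediate
11 | 6α-(pinacolatoboryl)-8α-hydroxy-8β,10β-dimethyl-9β-vinyldecalin-4-one | C=C[C@@H]1[C@@]2(C)CCCC(=O)C2[C@@H](B2OC(C)(C)C(C)(C)O2)C[C@@]1(C)O | intermediate
12 | 6α,8α-dihydroxy-8β,10β-dimethyl-9β-vinyl-5α-decalin-4-one | C=C[C@@H]1[C@@]2(C)CCCC(=O)[C@@H]2[C@@H](O)C[C@@]1(C)O | intermediate
13 | 8α-hydroxy-8β,10β-dimethyl-6α-(triethylsilyloxy)-9β-vinyl-5α-decalin-4-one | C=C[C@@H]1[C@@]2(C)CCCC(=O)[C@@H]2[C@@H](O[Si](CC)(CC)CC)C[C@@]1(C)O | intermediate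
14 | 8α-hydroxy-8β,10β-dimethyl-6α-(triethylsilyloxy)-9β-vinyl-5α-decalin-4-carbonitrile (C-4 epimers) | C=C[C@@H]1[C@@]2(C)CCCC(C#N)[C@@H]2[C@@H](O[Si](CC)(CC)CC)C[C@@]1(C)O | intermediate
15 | 6α,8α-dihydroxy-8β,10β-dimethyl-9β-vinyl-5α-decalin-4-carbonitrile (C-4 epimers) | C=C[C@@H]1[C@@]2(C)CCCC(C#N)[C@@H]2[C@@H](O)C[C@@]1(C)O | intermediate
16 | cyclic imidate (18-imino-18,6α-epoxy bridge; 4β-H) | C=C[C@@H]1[C@@]2(C)CCC[C@@H]3[C@@H]2[C@@H](OC3=N)C[C@@]1(C)O | intermediate
17 | 8α-hydroxy-8β,10β-dimethyl-9β-vinyl-5α-decalin-18,6α-olide (4β-H) | C=C[C@@H]1[C@@]2(C)CCC[C@@H]3[C@@H]2[C@@H](OC3=O)C[C@@]1(C)O | intermediate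
18 | 8α-hydroxy-4β,8β,10β-trimethyl-9β-vinyl-5α-decalin-18,6α-olide | C=C[C@@H]1[C@@]2(C)CCC[C@]3(C)[C@@H]2[C@@H](OC3=O)C[C@@]1(C)O | intermediate
19 | 4α-(hydroxymethyl)-4β,8β,10β-trimethyl-9β-vinyl-5α-decalin-6α,8α-diol | C=C[C@@H]1[C@@]2(C)CCC[C@@](C)(CO)[C@@H]2[C@@H](O)C[C@@]1(C)O | intermediate
20 | methacrolein (2-methylprop-2-enal) | CC(=C)C=O | starting material
21 | allenylboronic acid pinacol ester | C=C=CB1OC(C)(C)C(C)(C)O1 | starting material
22 | pinacol borate ester of 23 | CC1(C)OB(O[C@@H](C(C)=C)CC#C)OC1(C)C | intermediate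
23 | (R)-2-methylhex-1-en-5-yn-3-ol | O[C@@H](C(C)=C)CC#C | intermediate
24 | (R)-2-methylhept-1-en-5-yn-3-ol | O[C@@H](C(C)=C)CC#CC | intermediate
25 | (E)-alkenylzirconocene chloride from 24 (zirconium on the methyl-bearing carbon; hydroxyl drawn free) | O[C@@H](C(C)=C)C/C=C(\C)[Zr](Cl)(C1C=CC=C1)C1C=CC=C1 | intermediate
26 | (R,E)-6-iodo-2-methylhepta-1,5-dien-3-ol | O[C@@H](C(C)=C)C/C=C(\C)I | intermediate
27 | (R,E)-6-iodo-2-methylhepta-1,5-dien-3-yl acrylate | C=CC(=O)O[C@@H](C(C)=C)C/C=C(\C)I | intermediate
28 | (R)-5-[(E)-3-iodobut-2-en-1-yl]-4-methylfuran-2(5H)-one | CC1=CC(=O)O[C@@H]1C/C=C(\C)I | intermediate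
29 | B-alkyl-9-borabicyclo[3.3.1]nonane from 19 (boron on C-12) | C(C[C@@H]1[C@@]2(C)CCC[C@@](C)(CO)[C@@H]2[C@@H](O)C[C@@]1(C)O)B1C2CCCC1CCC2 | intermediate
30 | CNP0147582.1 | CC1=CC(=O)O[C@@H]1C/C=C(\C)CC[C@@H]1[C@@]2(C)CCC[C@@](C)(CO)[C@@H]2[C@@H](O)C[C@@]1(C)O | target

**Step count and risks**
Total step count: 16. Longest linear sequence: 11 (steps 1 to 10, then 16).

The three steps most likely to fail:

Step 3. The ring-closing allylboration has to build a 1,3-diaxial methyl/methyl interaction next to a quaternary carbon. It may therefore be slower than loss of methanol from the β-methoxy ketone, or it may leak through a boat transition state and erode the C-8/C-9 configuration. Fallback: from 5, step 3 is stopped cold (aqueous quench at −78 °C) so that adduct 7 is isolated. Oxidation of its allylboronate (NaBO3·4H2O, THF/H2O) gives the allylic alcohol F1, and CBr4/PPh3 gives the allylic bromide F2. CrCl2 in THF at 23 °C then generates an allylchromium species that adds to the methyl ketone through the same closed chair arrangement (intramolecular Nozaki–Hiyama allylation) and returns to 9.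

Step 9. Deprotonation of the axial C-4 hydrogen of the strained trans-fused lactone may be too slow, or the enolate too hindered on its β face, so that O-methylation of the tertiary alkoxide or decomposition takes over. Fallback: from nitrile 14, deprotonation with LiN(i-Pr)2 and hydroxymethylation with monomeric formaldehyde, expected from the equatorial α direction anti to the axial C-10 methyl, gives the 4β-cyano-4α-hydroxymethyl compound F3. DIBAL reduction and aqueous acid work-up give the 4β-aldehyde F4. Wolff–Kishner reduction (N2H4·H2O, KOH, diethylene glycol, 130 → 200 °C), which also cleaves the silyl ether, turns the formyl group into the 4β-methyl and returns to 19.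

Step 16. The aqueous base of the Suzuki–Miyaura coupling may epimerise the acidic γ-position of the butenolide or open the lactone before the slow B-alkyl transmetalation is complete. Fallback: from 19, hydrozirconation of the vinyl group (Cp2Zr(H)Cl, excess, THF) and quenching with N-bromosuccinimide give the primary bromide F5. Nickel-catalysed reductive cross-electrophile coupling of F5 with 28 (NiBr2·glyme, 4,4'-di-tert-butyl-2,2'-bipyridine, Mn powder, N,N-dimethylacetamide, 23 °C) needs no base and tolerates free hydroxyls and esters, and returns to 30.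

Further compounds
F1 | step 3 | (3R)-3-[(E)-3-hydroxyprop-1-en-1-yl]-2-(1-methoxy-3-oxobutyl)-3-methylcyclohexan-1-one | CC(=O)CC(OC)C1C(=O)CCC[C@]1(C)/C=C/CO
F2 | step 3 | (3R)-3-[(E)-3-bromoprop-1-en-1-yl]-2-(1-methoxy-3-oxobutyl)-3-methylcyclohexan-1-one | CC(=O)CC(OC)C1C(=O)CCC[C@]1(C)/C=C/CBr
F3 | step 9 | 8α-hydroxy-4α-(hydroxymethyl)-8β,10β-dimethyl-6α-(triethylsilyloxy)-9β-vinyl-5α-decalin-4β-carbonitrile | C=C[C@@H]1[C@@]2(C)CCC[C@@](C#N)(CO)[C@@H]2[C@@H](O[Si](CC)(CC)CC)C[C@@]1(C)O
F4 | step 9 | 8α-hydroxy-4α-(hydroxymethyl)-8β,10β-dimethyl-6α-(triethylsilyloxy)-9β-vinyl-5α-decalin-4β-carbaldehyde | C=C[C@@H]1[C@@]2(C)CCC[C@@](C=O)(CO)[C@@H]2[C@@H](O[Si](CC)(CC)CC)C[C@@]1(C)O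
F5 | step 16 | 9β-(2-bromoethyl)-4α-(hydroxymethyl)-4β,8β,10β-trimethyl-5α-decalin-6α,8α-diol | BrCC[C@@H]1[C@@]2(C)CCC[C@@](C)(CO)[C@@H]2[C@@H](O)C[C@@]1(C)O
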